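**Assumptions (two lines)**
- Coloratanin A has no stereocentres. The tertiary carbinol carries two identical methyls and the prenyl alkene has two identical methyls, so "single enantiomer" has no content here.
- Building blocks are numbered. Simple reagents are named with SMILES in each step and are not numbered.

## Retrosynthetic overview
1. Disconnect C3–C1′ of the isoflavone by Suzuki–Miyaura coupling: a 6-prenyl-3-iodochromone plus a B-ring aryl-Bpin that already carries the 3-hydroxy-3-methylbutyl chain.
2. Disconnect the ArCH2–CH2C(OH)Me2 bond by the proposed new hydroxy-directed anti-Markovnikov NiH hydroarylation of 2-methylbut-3-en-2-ol with 4-bromo-2-iodophenol.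
3. Form the pyranone ring first, by enaminone/I2 cyclisation of a 2-hydroxyacetophenone with only one free ortho-OH, so ring closure is unambiguous.
4. Place the A-ring prenyl at C6 by Claisen rearrangement of the 5-O-allyl ether, then cross-metathesis. C6 is the only free ortho position of O5, because the other ortho carbon, C4a, is the ring fusion.
5. Order of bond/ring formation: C ring, then C6 prenyl, then the B-ring chain (separate fragment), then the C3–aryl bond, then the final fluoride desilylation (no acid anywhere near the end).

## Route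

**Step 1**
Reactants: 1 (2′,4′,6′-trihydroxyacetophenone)
Product: 2 (2′,6′-dihydroxy-4′-(triisopropylsilyloxy)acetophenone)
Conditions: TIPSCl, imidazole, DMF, 0 °C → rt, 4 h
Reagents that add atoms: TIPSCl, CC(C)[Si](Cl)(C(C)C)C(C)C
Why: The unchelated, most acidic 4-OH is silylated selectively over the two carbonyl-chelated ortho OHs (silyl ether formation). No stereocentre is involved.

**Step 2**
Reactants: 2
Product: 3 (2′-allyloxy-6′-hydroxy-4′-(TIPSO)acetophenone)
Conditions: allyl bromide (1.05 equiv), K2CO3 (1.1 equiv), acetone, 50 °C, 12 h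
Reagents that add atoms: allyl bromide, C=CCBr
Why: The two ortho OHs are equivalent, so mono-O-allylation gives a single constitutional isomer (Williamson etherification). The bis-allyl byproduct is separable.

**Step 3**
Reactants: 3
Product: 4 ((E)-enaminone, 1-(2-allyloxy-6-hydroxy-4-TIPSO-phenyl)-3-(dimethylamino)prop-2-en-1-one)
Conditions: DMF-DMA (3 equiv), toluene, 90 °C, 6 h
Reagents that add atoms: DMF-DMA, CN(C)C(OC)OC
Why: The acetyl CH3 condenses with DMF-DMA (enaminone formation); the chelated OH is untouched.

**Step 4**
Reactants: 4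
Product: 5 (5-allyloxy-3-iodo-7-(TIPSO)chromen-4-one)
Conditions: I2 (1.5 equiv), CHCl3, rt, 3 h; Na2S2O3 work-up
Reagents that add atoms: I2, II
Why: α-Iodination of the enaminone, then oxa-Michael addition of the only free phenol and loss of Me2NH (Gammill 3-iodochromone synthesis). Ring closure is regiochemically unambiguous because O5 is capped. No stereocentre.

**Step 5**
Reactants: 5
Product: 6 (6-allyl-5-hydroxy-3-iodo-7-(TIPSO)chromen-4-one)
Conditions: N,N-diethylaniline, 190 °C (microwave), 1 h
Reagents that add atoms: none
Why: Aromatic Claisen [3,3] rearrangement of the 5-O-allyl ether. The only free ortho carbon is C6 (C4a is blocked), so C6 selectivity is absolute. Tautomerisation restores the chelated 5-OH.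

**Step 6**
Reactants: 6
Product: 7 (6-prenyl-5-hydroxy-3-iodo-7-(TIPSO)chromen-4-one)
Conditions: Hoveyda–Grubbs II (5 mol%), 1,4-benzoquinone (10 mol%), 2-methylbut-2-ene (20 equiv), CH2Cl2, 40 °C, sealed tube, 16 h
Reagents that add atoms: 2-methylbut-2-ene, CC=C(C)C (supplies the =CMe2 terminus; propene is lost)
Why: Olefin cross-metathesis converts the terminal allyl to the trisubstituted prenyl alkene. Benzoquinone suppresses Ru–H isomerisation to the propenyl arene.

**Step 7**
Reactants: 8 (4-bromo-2-iodophenol) + 9 (2-methylbut-3-en-2-ol)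
Product: 10 (4-bromo-2-(3-hydroxy-3-methylbutyl)phenol)
Conditions: NiBr2·diglyme (10 mol%), dtbbpy (12 mol%), (EtO)2MeSiH (3.5 equiv), K3PO4 (3 equiv), DMA, 25 °C, 24 h (alkene 2 equiv)
Reagents that add atoms: none (silane supplies only H)
Why: Proposed new method: hydroxy-directed anti-Markovnikov NiH hydroarylation of a free tertiary allylic alcohol with an unprotected o-iodophenol. Ni–H, formed from Ni(II) and silane, binds the tertiary alkoxide. Syn-hydronickelation then places Ni on the terminal carbon, giving a five-membered oxa-nickelacycle, whereas Markovnikov insertion would give a strained four-membered one. The quaternary carbinol carbon blocks chain-walking beyond C3. Phenoxide-assisted oxidative addition of C–I (faster than C–Br) and C(sp2)–C(sp3) reductive elimination give the linear ArCH2CH2C(OH)Me2 chain. Closest known reactions are native-directing-group NiH anti-Markovnikov hydroarylation of alkenyl amides and Ni-catalysed reductive Heck coupling. No stereocentre is formed.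

**Step 8**
Reactants: 10
Product: 11 (2-(3-hydroxy-3-methylbutyl)-4-(pinacolboryl)phenol)
Conditions: B2pin2 (1.2 equiv), Pd(dppf)Cl2 (5 mol%), KOAc (3 equiv), dioxane, 90 °C, 6 h
Reagents that add atoms: B2pin2, CC1(C)OB(OC1(C)C)B1OC(C)(C)C(C)(C)O1
Why: Miyaura borylation of the aryl bromide; the free phenol and tertiary alcohol are tolerated.

**Step 9**
Reactants: 7 + 11
Product: 12 (3-aryl isoflavone: 5-hydroxy-6-prenyl-7-OTIPS, B ring 4′-OH/3′-CH2CH2C(OH)Me2)
Conditions: Pd(PPh3)4 (5 mol%), Na2CO3 (3 equiv), DME/H2O 4:1, 80 °C, 8 h (11 at 1.3 equiv)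
Reagents that add atoms: none
Why: Suzuki–Miyaura coupling of the 3-iodochromone. 4-Hydroxyarylboronates are known to couple under these mild carbonate conditions. Prenyl, the chelated 5-OH and the tertiary alcohol are inert. No stereocentre.

**Step 10**
Reactants: 12
Product: 13 (Coloratanin A)
Conditions: TBAF (1.5 equiv), AcOH (1.5 equiv), THF, 0 °C, 30 min
Reagents that add atoms: none
Why: Fluoride cleavage of the aryl TIPS ether under buffered, non-acidic conditions. This avoids acid-promoted chromane formation from the prenyl phenol or the ortho-(3-hydroxy-3-methylbutyl)phenol. The product is achiral.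

## Compound list
1 | 2′,4′,6′-trihydroxyacetophenone | CC(=O)c1c(O)cc(O)cc1O | starting material
2 | 2′,6′-dihydroxy-4′-(TIPSO)acetophenone | CC(=O)c1c(O)cc(O[Si](C(C)C)(C(C)C)C(C)C)cc1O | intermediate
3 | 2′-allyloxy-6′-hydroxy-4′-(TIPSO)acetophenone | CC(=O)c1c(O)cc(O[Si](C(C)C)(C(C)C)C(C)C)cc1OCC=C | intermediate
4 | enaminone of 3 | CN(C)/C=C/C(=O)c1c(O)cc(O[Si](C(C)C)(C(C)C)C(C)C)cc1OCC=C | intermediate
5 | 5-allyloxy-3-iodo-7-(TIPSO)chromone | O=c1c(I)coc2cc(O[Si](C(C)C)(C(C)C)C(C)C)cc(OCC=C)c12 | intermediate
6 | 6-allyl-5-hydroxy-3-iodo-7-(TIPSO)chromone | C=CCc1c(O[Si](C(C)C)(C(C)C)C(C)C)cc2occ(I)c(=O)c2c1O | intermediate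
7 | 6-prenyl-5-hydroxy-3-iodo-7-(TIPSO)chromone | CC(C)=CCc1c(O[Si](C(C)C)(C(C)C)C(C)C)cc2occ(I)c(=O)c2c1O | intermediate
8 | 4-bromo-2-iodophenol | Oc1ccc(Br)cc1I | starting material
9 | 2-methylbut-3-en-2-ol | C=CC(C)(C)O | starting material
10 | 4-bromo-2-(3-hydroxy-3-methylbutyl)phenol | CC(C)(O)CCc1cc(Br)ccc1O | intermediate
11 | 2-(3-hydroxy-3-methylbutyl)-4-(Bpin)phenol | CC(C)(O)CCc1cc(B2OC(C)(C)C(C)(C)O2)ccc1O | intermediate
12 | 7-TIPS isoflavone precursor | CC(C)=CCc1c(O[Si](C(C)C)(C(C)C)C(C)C)cc2occ(-c3ccc(O)c(CCC(C)(C)O)c3)c(=O)c2c1O | intermediate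
13 | Coloratanin A | CC(C)=CCc1c(O)cc2occ(-c3ccc(O)c(CCC(C)(C)O)c3)c(=O)c2c1O | target

## Totals
- Total steps: 10.
- Longest linear sequence: 8 steps (1 → 2 → 3 → 4 → 5 → 6 → 7 → 12 → 13; steps 1–6, 9, 10).

## Three steps most likely to fail
1. **Step 7 (proposed new NiH hydroarylation).** Possible problems are branched or Heck-type products, C–Br competition, or silane consumption by the free OH groups.
   Fallback (known chemistry, different approach): 5-bromosalicylaldehyde + acetone/NaOH (aldol condensation) → benzalacetone; Stryker's-reagent conjugate reduction; then excess MeMgBr to the tertiary alcohol. This gives 10 without any Ni step.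
2. **Step 5 (thermal Claisen of a 3-iodochromone with a bulky ortho-OTIPS).** The rearrangement may be slow, or the vinyl iodide may decompose at 190 °C.
   Fallback: perform the Claisen earlier on acetophenone 3, where it is regiospecific at C5 because C1 is blocked. Then run enaminone/I2 cyclisation with two free ortho OHs, relying on the sterically favoured unhindered OH to close the ring (isomers separated chromatographically).
3. **Step 6 (allyl → prenyl cross-metathesis).** Expect incomplete conversion and propenyl isomerisation.
   Fallback: Lemieux–Johnson cleavage of the allyl group to the aldehyde, then Wittig olefination with Me2C=PPh3 (from isopropyltriphenylphosphonium iodide) to install the prenyl group.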